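**Retrosynthetic overview**
1. Target ⇒ (retro-lactonisation, then retro-aldol at the quaternary carbon) two arylpyruvate units, as in the biosynthetic dimerisation: a persilylated 4-hydroxyphenylpyruvate donor and a methyl arylpyruvate acceptor. The (R) quaternary centre is set in this last step by a chiral divalent-copper bis(oxazoline) Lewis acid.
2. Acceptor keto ester ⇒ Boc-dehydroamino ester ⇒ Heck coupling of a 5-bromo-dihydrobenzofuran with methyl 2-(Boc-amino)acrylate.
3. Dihydrobenzofuran ⇒ ortho-prenylphenol by Shi epoxidation and 5-exo phenoxide opening of the prenyl epoxide (sets the (S) centre) ⇒ 4-bromophenol + prenyl bromide.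
4. Ring order: dihydrobenzofuran ring first (step 2), butenolide ring last (step 6). Closing the aryl ether first leaves the acceptor without a free phenol, so it needs no protecting group.

Assumption: the target is taken as drawn, (2R) at the butenolide carbon and (2S) at the dihydrobenzofuran carbon; arylpyruvates are drawn as keto tautomers although they exist largely as (Z)-enols.

**Step 1**
Reactants: 1 4-bromophenol; 2 1-bromo-3-methylbut-2-ene (prenyl bromide)
Product: 3 4-bromo-2-(3-methylbut-2-en-1-yl)phenol
Conditions: NaH (1.0 equiv), toluene, 0 °C; then 2, rt, 16 h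
Reagents that add atoms: none
Why: Ortho-selective C-alkylation of a sodium phenoxide in a non-polar solvent (Claisen-type C-prenylation, the laboratory counterpart of aromatic prenyl transfer): the tight ion pair delivers the allylic bromide to the ortho carbon, the para position is blocked by bromine, and no stereocentre is formed.

**Step 2**
Reactants: 3 4-bromo-2-(3-methylbut-2-en-1-yl)phenol
Product: 5 2-[(2S)-5-bromo-2,3-dihydro-1-benzofuran-2-yl]propan-2-ol, via epoxide 4 (not isolated)
Conditions: D-fructose-derived Shi ketone (30 mol %), KHSO5 (as 2KHSO5·KHSO4·K2SO4, 1.4 equiv), K2CO3, Bu4NHSO4 (cat.), MeCN/CH2(OMe)2/aq. Na2B4O7 buffer, pH about 10.5, 0 °C, 2 h; then rt, 3 h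
Reagents that add atoms: potassium peroxymonosulfate (KHSO5), [K+].[O-]S(=O)(=O)OO
Why: Shi asymmetric epoxidation followed by base-mediated 5-exo-tet epoxide opening: the dioxirane of the D-fructose-derived ketone attacks the trisubstituted prenyl olefin through the spiro transition state to give the (R)-epoxide 4, and at pH about 10.5 the ortho phenoxide opens it at the secondary carbon with inversion, which sets the (S) centre of 5 and leaves the epoxide oxygen as the tertiary alcohol.

**Step 3**
Reactants: 5 2-[(2S)-5-bromo-2,3-dihydro-1-benzofuran-2-yl]propan-2-ol; 6 methyl 2-[(tert-butoxycarbonyl)amino]prop-2-enoate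
Product: 7 methyl (2Z)-2-[(tert-butoxycarbonyl)amino]-3-[(2S)-2-(2-hydroxypropan-2-yl)-2,3-dihydro-1-benzofuran-5-yl]prop-2-enoate
Conditions: Pd2(dba)3 (2.5 mol %), [HP(t-Bu)3]BF4 (10 mol %), Cy2NMe (1.5 equiv), 1,4-dioxane, 60 °C
Reagents that add atoms: none
Why: Mizoroki–Heck reaction: the bulky electron-rich phosphine lets zerovalent palladium add to the electron-rich aryl bromide under mild conditions, insertion occurs at the CH2 terminus of the amidoacrylate and β-hydride elimination gives the (Z)-dehydroamino ester, with the free tertiary alcohol and the stereocentre untouched.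

**Step 4**
Reactants: 7 methyl (2Z)-2-[(tert-butoxycarbonyl)amino]-3-[(2S)-2-(2-hydroxypropan-2-yl)-2,3-dihydro-1-benzofuran-5-yl]prop-2-enoate
Product: 9 methyl 3-[(2S)-2-(2-hydroxypropan-2-yl)-2,3-dihydro-1-benzofuran-5-yl]-2-oxopropanoate, via enamino ester 8 (not isolated)
Conditions: CF3CO2H/CH2Cl2 (1:4), 0 °C, 1 h; then H2O, THF, rt; used promptly under argon
Reagents that add atoms: water, O
Why: Acidolytic Boc cleavage followed by enamine hydrolysis: the liberated enamino ester 8 tautomerises to the α-imino ester, which water converts into the α-keto ester, while the short cold acid treatment spares the tertiary alcohol (its ionisation is disfavoured by the adjacent ether oxygen) and does not touch the stereocentre.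

**Step 5**
Reactants: 10 3-(4-hydroxyphenyl)-2-oxopropanoic acid
Product: 11 trimethylsilyl (2Z)-2-[(trimethylsilyl)oxy]-3-{4-[(trimethylsilyl)oxy]phenyl}prop-2-enoate
Conditions: Me3SiCl (3.3 equiv), Et3N (3.5 equiv), THF, 0 °C to rt; filtered under argon, concentrated, used crude
Reagents that add atoms: chlorotrimethylsilane, C[Si](C)(C)Cl
Why: Exhaustive O-silylation of an acid that is already largely enolised: carboxyl, enol and phenol hydroxyls are all capped, which fixes the donor half as a (Z)-enol silane that can act only as a nucleophile, in the same way the known pyruvate-derived bis-silyl reagent is made.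

**Step 6**
Reactants: 9 methyl 3-[(2S)-2-(2-hydroxypropan-2-yl)-2,3-dihydro-1-benzofuran-5-yl]-2-oxopropanoate; 11 trimethylsilyl (2Z)-2-[(trimethylsilyl)oxy]-3-{4-[(trimethylsilyl)oxy]phenyl}prop-2-enoate
Product: 14 methyl (2R)-4-hydroxy-3-(4-hydroxyphenyl)-2-{[(2S)-2-(2-hydroxypropan-2-yl)-2,3-dihydro-1-benzofuran-5-yl]methyl}-5-oxo-2,5-dihydrofuran-2-carboxylate, via silylated aldol adduct 12 (not isolated), via hydroxy keto acid 13 (not isolated)
Conditions: Cu(OTf)2 (10 mol %), (R,R)-t-Bu-box [2,2′-(propane-2,2-diyl)bis((4R)-4-tert-butyl-4,5-dihydrooxazole), 11 mol %], 11 (2 equiv), THF, −78 to −20 °C, 9 added over 6 h; then 1 M HCl, THF, rt to 40 °C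
Reagents that add atoms: none
Why: Proposed new method: the keto tautomer of 9 chelates divalent copper through its two adjacent carbonyls in a square-planar complex whose Si face is shielded by a tert-butyl group of the (R,R) ligand, so enol silane 11 adds in Mukaiyama fashion to the Re face and sets the (R) quaternary carbinol, silyl transfer turns the catalyst over, and aqueous acid then strips the silyl groups so that the tertiary hydroxyl lactonises onto the α-keto acid and the ring enolises to the butenolide; the closest known reactions are the copper–bis(oxazoline)-catalysed aldol additions of enol silanes to pyruvate esters (where the (S,S) ligand gives Si-face attack) and the copper–bis(oxazoline)-catalysed pyruvate homo-aldol that lactonises to isotetronic acids, and slow addition of 9 to excess 11 keeps the free enol of 9 from competing as a donor.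

**Compound list**
1 | 4-bromophenol | Oc1ccc(Br)cc1 | starting material
2 | 1-bromo-3-methylbut-2-ene (prenyl bromide) | CC(C)=CCBr | starting material
3 | 4-bromo-2-(3-methylbut-2-en-1-yl)phenol | CC(C)=CCc1cc(Br)ccc1O | intermediate
4 | 4-bromo-2-{[(2R)-3,3-dimethyloxiran-2-yl]methyl}phenol (formed in the flask in step 2) | CC1(C)O[C@@H]1Cc1cc(Br)ccc1O | intermediate
5 | 2-[(2S)-5-bromo-2,3-dihydro-1-benzofuran-2-yl]propan-2-ol | Brc1ccc2c(c1)C[C@@H](C(C)(C)O)O2 | intermediate
6 | methyl 2-[(tert-butoxycarbonyl)amino]prop-2-enoate | COC(=O)C(=C)NC(=O)OC(C)(C)C | starting material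
7 | methyl (2Z)-2-[(tert-butoxycarbonyl)amino]-3-[(2S)-2-(2-hydroxypropan-2-yl)-2,3-dihydro-1-benzofuran-5-yl]prop-2-enoate | COC(=O)/C(NC(=O)OC(C)(C)C)=C/c1ccc2c(c1)C[C@@H](C(C)(C)O)O2 | intermediate
8 | methyl (2Z)-2-amino-3-[(2S)-2-(2-hydroxypropan-2-yl)-2,3-dihydro-1-benzofuran-5-yl]prop-2-enoate (formed in the flask in step 4) | COC(=O)/C(N)=C/c1ccc2c(c1)C[C@@H](C(C)(C)O)O2 | intermediate
9 | methyl 3-[(2S)-2-(2-hydroxypropan-2-yl)-2,3-dihydro-1-benzofuran-5-yl]-2-oxopropanoate | COC(=O)C(=O)Cc1ccc2c(c1)C[C@@H](C(C)(C)O)O2 | intermediate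
10 | 3-(4-hydroxyphenyl)-2-oxopropanoic acid | O=C(O)C(=O)Cc1ccc(O)cc1 | starting material
11 | trimethylsilyl (2Z)-2-[(trimethylsilyl)oxy]-3-{4-[(trimethylsilyl)oxy]phenyl}prop-2-enoate | C[Si](C)(C)O/C(C(=O)O[Si](C)(C)C)=C\c1ccc(O[Si](C)(C)C)cc1 | intermediate
12 | 1-methyl 5-(trimethylsilyl) (2R)-2-{[(2S)-2-(2-hydroxypropan-2-yl)-2,3-dihydro-1-benzofuran-5-yl]methyl}-4-oxo-2-[(trimethylsilyl)oxy]-3-{4-[(trimethylsilyl)oxy]phenyl}pentanedioate (both C3 epimers; formed in the flask in step 6) | COC(=O)[C@@](O[Si](C)(C)C)(Cc1ccc2c(c1)C[C@@H](C(C)(C)O)O2)C(c1ccc(O[Si](C)(C)C)cc1)C(=O)C(=O)O[Si](C)(C)C | intermediate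
13 | (4R)-4-hydroxy-4-{[(2S)-2-(2-hydroxypropan-2-yl)-2,3-dihydro-1-benzofuran-5-yl]methyl}-3-(4-hydroxyphenyl)-5-methoxy-2,5-dioxopentanoic acid (both C3 epimers; formed in the flask in step 6) | COC(=O)[C@@](O)(Cc1ccc2c(c1)C[C@@H](C(C)(C)O)O2)C(c1ccc(O)cc1)C(=O)C(=O)O | intermediate
14 | methyl (2R)-4-hydroxy-3-(4-hydroxyphenyl)-2-{[(2S)-2-(2-hydroxypropan-2-yl)-2,3-dihydro-1-benzofuran-5-yl]methyl}-5-oxo-2,5-dihydrofuran-2-carboxylate | COC(=O)[C@]1(Cc2ccc3c(c2)C[C@@H](C(C)(C)O)O3)OC(=O)C(O)=C1c1ccc(O)cc1 | target

**Totals and risks**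
Total step count: 6. Longest linear sequence: 5 steps (steps 1, 2, 3, 4 and 6 from 4-bromophenol); step 5 is a one-step side branch.

The three steps most likely to fail are step 6, step 2 and step 3.

Step 6 is the main risk. Compound 9 rests largely as its enol, so the copper catalyst may turn over slowly, silyl groups may scramble between 11 and the enol of 9, and the facial sense is assigned only by analogy with simple pyruvates. If the sense of induction proves opposite, the enantiomeric ligand is used. If the catalytic union itself fails, catalyst control is given up. The fallback sets out from 9 and 10. Acid 10 is esterified (MeOH, cat. H2SO4) to methyl 3-(4-hydroxyphenyl)-2-oxopropanoate F1. F1 (3 equiv) is condensed with 9 by the classical base-mediated arylpyruvate aldol–lactonisation (DBU, DMF, 0 °C to rt; then aq. HCl). Because 9 already carries the (S) centre, the cross product forms as two C2 epimers, 14 and methyl (2S)-4-hydroxy-3-(4-hydroxyphenyl)-2-{[(2S)-2-(2-hydroxypropan-2-yl)-2,3-dihydro-1-benzofuran-5-yl]methyl}-5-oxo-2,5-dihydrofuran-2-carboxylate F2. These are diastereomers and are separated, together with the symmetrical dimers, by preparative reversed-phase HPLC. The cross-selectivity is only statistical, so the yield will be low. The route is rejoined at 14.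

Step 2 may fail because the free phenoxide could be oxidised by the dioxirane before the olefin is consumed. The fallback sets out from 3 and masks the phenol first. Acetylation (Ac2O, pyridine) gives 4-bromo-2-(3-methylbut-2-en-1-yl)phenyl acetate F3. The same Shi epoxidation gives 4-bromo-2-{[(2R)-3,3-dimethyloxiran-2-yl]methyl}phenyl acetate F4. K2CO3 in MeOH then releases the phenoxide, which cyclises through 4. The route is rejoined at 5.

Step 3 may fail because the aryl bromide is electron-rich and acrylate 6 polymerises easily on heating. The fallback sets out from 5 and replaces cross-coupling by olefination. Bromine–lithium exchange (n-BuLi, 2.2 equiv, THF, −78 °C) and a DMF quench give (2S)-2-(2-hydroxypropan-2-yl)-2,3-dihydro-1-benzofuran-5-carbaldehyde F5. Horner–Wadsworth–Emmons reaction of F5 with commercial methyl 2-[(tert-butoxycarbonyl)amino]-2-(dimethoxyphosphoryl)acetate (1,1,3,3-tetramethylguanidine, THF, −78 °C to rt) gives the dehydroamino ester. The route is rejoined at 7.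

**Further compounds**
F1 | step 6 | methyl 3-(4-hydroxyphenyl)-2-oxopropanoate | COC(=O)C(=O)Cc1ccc(O)cc1
F2 | step 6 | methyl (2S)-4-hydroxy-3-(4-hydroxyphenyl)-2-{[(2S)-2-(2-hydroxypropan-2-yl)-2,3-dihydro-1-benzofuran-5-yl]methyl}-5-oxo-2,5-dihydrofuran-2-carboxylate | COC(=O)[C@@]1(Cc2ccc3c(c2)C[C@@H](C(C)(C)O)O3)OC(=O)C(O)=C1c1ccc(O)cc1
F3 | step 2 | 4-bromo-2-(3-methylbut-2-en-1-yl)phenyl acetate | CC(=O)Oc1ccc(Br)cc1CC=C(C)C
F4 | step 2 | 4-bromo-2-{[(2R)-3,3-dimethyloxiran-2-yl]methyl}phenyl acetate | CC1(C)O[C@@H]1Cc1cc(Br)ccc1OC(C)=O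
F5 | step 3 | (2S)-2-(2-hydroxypropan-2-yl)-2,3-dihydro-1-benzofuran-5-carbaldehyde | O=Cc1ccc2c(c1)C[C@@H](C(C)(C)O)O2
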